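**Plan**

- Ring names: ring A/ring C = benzo/pyran ring of the 3,4-diarylchroman (O1, C2, C3, C4, C4a, C8a); ring B = dimethoxyphenol ring on C3; ring E = central benzene on C4; ring F/ring G = pyran/benzo ring of the second chroman (primed atoms).
- Cuts (retro): the four O–benzyl bonds; the C2 oxidation level (chroman from chroman-2-ol); then O1–C2 and C3–C4 of ring C in one event (o-quinone methide of ring A plus enamine of the ring-B acetaldehyde); then C4–C4a (aryllithium/aldehyde); in the second chroman O1'–C8a' (C–O coupling) and C3'–C4' (auxiliary alkylation); last the ArCH2–CO2H bond on ring E (carboxylation of methyl orsellinate).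
- Forward: ring E comes from methyl orsellinate, ring F is built on its methyl carbon, ring A is added as an aryllithium, ring C closes last; one reduction and one hydrogenolysis finish.
- Enabling feature: O1 on ring A is ortho to the benzylic C4, so O1–C8a–C4a–C4 can be unmasked as a 1-oxadiene (o-quinone methide) with ring E on its terminus; C2 is a CH2 bound only to O1 and C3, so it can be carried as an aldehyde carbon, which makes C3 an enamine carbon and afterwards an epimerisable centre.
- Stereochemistry: C3' (R) from the (R)-4-benzyloxazolidinone alkylation; C4 (S) by catalyst control in the key step; C3 (R) relayed from C4 by thermodynamic equilibration (trans) through the ring-chain tautomerism of the lactol.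

Key step: step 16

Assumption: the sense of induction of the (R)-prolinol catalyst in step 16 is assigned by analogy with its enamine additions to nitroalkenes; the carbinol carbon of 24 and C2 of 28 are carried as epimer mixtures because both centres are removed later.

**Route**

Step 1
Reactants: 1 2-bromo-4-hydroxybenzaldehyde
Product: 2 4-(benzyloxy)-2-bromobenzaldehyde
Conditions: BnBr, K2CO3, DMF, rt
Reagents that add atoms: benzyl bromide, BrCc1ccccc1
Why: Williamson etherification of the phenoxide on benzyl bromide, to which the aldehyde and aryl bromide are inert.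

Step 2
Reactants: 2 4-(benzyloxy)-2-bromobenzaldehyde
Product: 3 [4-(benzyloxy)-2-bromophenyl]methanol
Conditions: NaBH4, MeOH, 0 °C
Reagents that add atoms: none
Why: Chemoselective borohydride reduction of the aldehyde.

Step 3
Reactants: 3 [4-(benzyloxy)-2-bromophenyl]methanol
Product: 4 4-(benzyloxy)-2-bromo-1-(bromomethyl)benzene
Conditions: PBr3, CH2Cl2, 0 °C
Reagents that add atoms: phosphorus tribromide, BrP(Br)Br
Why: Bromide displaces the phosphite ester of the electron-rich benzylic alcohol (SN2), leaving the benzyl ether intact.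

Step 4
Reactants: 5 methyl 2,4-dihydroxy-6-methylbenzoate (methyl orsellinate)
Product: 6 methyl 4-(benzyloxy)-2-hydroxy-6-methylbenzoate
Conditions: BnBr (1.05 equiv), K2CO3, acetone, reflux
Reagents that add atoms: benzyl bromide, BrCc1ccccc1
Why: Regioselective Williamson etherification, since the 2-OH is hydrogen-bonded to the ester carbonyl and only the 4-OH is alkylated.

Step 5
Reactants: 6 methyl 4-(benzyloxy)-2-hydroxy-6-methylbenzoate
Product: 7 methyl 4-(benzyloxy)-2-methoxy-6-methylbenzoate
Conditions: MeI, K2CO3, DMF, 50 °C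
Reagents that add atoms: iodomethane, CI
Why: Williamson methylation of the remaining chelated phenol under more forcing conditions.

Step 6
Reactants: 7 methyl 4-(benzyloxy)-2-methoxy-6-methylbenzoate
Product: 9 2-[5-(benzyloxy)-3-methoxy-2-(methoxycarbonyl)phenyl]acetic acid, via benzylic lithio species 8 (not isolated)
Conditions: LiN(i-Pr)2, THF, −78 °C; CO2; aq. HCl
Reagents that add atoms: carbon dioxide, O=C=O
Why: Lateral lithiation of the o-toluate gives the ester-stabilised benzylic anion 8, which is carboxylated to the homophthalic half ester.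

Step 7
Reactants: 9 2-[5-(benzyloxy)-3-methoxy-2-(methoxycarbonyl)phenyl]acetic acid; 10 (4R)-4-benzyl-1,3-oxazolidin-2-one
Product: 12 methyl 4-(benzyloxy)-2-{2-[(4R)-4-benzyl-2-oxo-1,3-oxazolidin-3-yl]-2-oxoethyl}-6-methoxybenzoate, via mixed pivalic anhydride 11 (not isolated)
Conditions: t-BuCOCl, Et3N, THF, −20 °C; then 10, LiCl, rt
Reagents that add atoms: none
Why: N-acylation of the oxazolidinone by the mixed anhydride 11 (standard attachment of an Evans auxiliary); the hindered aryl ester does not react.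

Step 8
Reactants: 12 methyl 4-(benzyloxy)-2-{2-[(4R)-4-benzyl-2-oxo-1,3-oxazolidin-3-yl]-2-oxoethyl}-6-methoxybenzoate; 4 4-(benzyloxy)-2-bromo-1-(bromomethyl)benzene
Product: 14 methyl 4-(benzyloxy)-2-{(2R)-1-[(4R)-4-benzyl-2-oxo-1,3-oxazolidin-3-yl]-3-[4-(benzyloxy)-2-bromophenyl]-1-oxopropan-2-yl}-6-methoxybenzoate, via sodium Z-enolate 13 (not isolated)
Conditions: NaN(SiMe3)2, THF, −78 °C; then 4, −78 to −40 °C
Reagents that add atoms: none
Why: Evans asymmetric alkylation, in which the chelated Z-enolate 13 is benzylated on the face opposite the benzyl group of the auxiliary, setting the future C3' as R.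

Step 9
Reactants: 14 the alkylated imide
Product: 15 (2R)-2-[5-(benzyloxy)-2-(hydroxymethyl)-3-methoxyphenyl]-3-[4-(benzyloxy)-2-bromophenyl]propan-1-ol
Conditions: LiAlH4, THF, 0 °C to rt
Reagents that add atoms: none
Why: Hydride reduction cleaves the imide to the primary alcohol (future C2') and reduces the aryl ester to the benzylic alcohol, leaving the stereocentre as a non-epimerisable carbinol β-carbon.

Step 10
Reactants: 15 the diol
Product: 16 {4-(benzyloxy)-2-[(3R)-7-(benzyloxy)-3,4-dihydro-2H-chromen-3-yl]-6-methoxyphenyl}methanol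
Conditions: Pd(OAc)2 (5 mol %), 2-(di-tert-butylphosphino)-1,1'-binaphthyl (6 mol %), Cs2CO3, toluene, 70 °C
Reagents that add atoms: none
Why: Intramolecular Buchwald–Hartwig etherification closes ring F through a six-membered palladacycle from the primary alcohol, whereas the benzylic alcohol would need an eight-membered ring.

Step 11
Reactants: 16 the chromanyl benzyl alcohol
Product: 17 4-(benzyloxy)-2-[(3R)-7-(benzyloxy)-3,4-dihydro-2H-chromen-3-yl]-6-methoxybenzaldehyde
Conditions: MnO2, CH2Cl2, rt
Reagents that add atoms: none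
Why: Selective MnO2 oxidation of the electron-rich benzylic alcohol to the aldehyde, whose carbon becomes C4.

Step 12
Reactants: 18 2-hydroxy-4,5-dimethoxybenzaldehyde
Product: 19 2-(benzyloxy)-4,5-dimethoxybenzaldehyde
Conditions: BnBr, K2CO3, DMF, rt
Reagents that add atoms: benzyl bromide, BrCc1ccccc1
Why: Williamson etherification, which protects the ring-B phenol that would otherwise cyclise onto the homologated aldehyde.

Step 13
Reactants: 19 2-(benzyloxy)-4,5-dimethoxybenzaldehyde
Product: 20 1-(benzyloxy)-4,5-dimethoxy-2-(2-methoxyethenyl)benzene (E/Z mixture)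
Conditions: Ph3P(CH2OMe)Cl, KOt-Bu, THF, 0 °C to rt
Reagents that add atoms: (methoxymethyl)triphenylphosphonium chloride, COC[P+](c1ccccc1)(c1ccccc1)c1ccccc1.[Cl-]
Why: Wittig methoxymethylenation for one-carbon homologation; the alkene geometry is irrelevant.

Step 14
Reactants: 20 the enol ether
Product: 21 2-[2-(benzyloxy)-4,5-dimethoxyphenyl]acetaldehyde
Conditions: aq. HCl, THF, 40 °C
Reagents that add atoms: water, O
Why: Acid hydrolysis of the enol ether gives the arylacetaldehyde, which is used at once.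

Step 15
Reactants: 22 5-(benzyloxy)-2-bromophenol; 17 the ring-E aldehyde
Product: 24 5-(benzyloxy)-2-[{4-(benzyloxy)-2-[(3R)-7-(benzyloxy)chroman-3-yl]-6-methoxyphenyl}(hydroxy)methyl]phenol (both carbinol epimers), via dilithio phenoxide 23 (not isolated)
Conditions: 22, n-BuLi (2.1 equiv), THF, −78 to 0 °C; then 17, −78 °C to rt; H2O
Reagents that add atoms: none
Why: Deprotonation and bromine–lithium exchange give the C,O-dilithio species 23, which adds 1,2 to the aldehyde without α-hydrogens; the new carbinol centre is planarised in the next step.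

Step 16
Reactants: 24 the o-hydroxybenzhydrol; 21 2-[2-(benzyloxy)-4,5-dimethoxyphenyl]acetaldehyde
Product: 28 (3R,4S)-7-(benzyloxy)-3-[2-(benzyloxy)-4,5-dimethoxyphenyl]-4-{4-(benzyloxy)-2-[(3R)-7-(benzyloxy)chroman-3-yl]-6-methoxyphenyl}chroman-2-ol (both anomers), via o-quinone methide 25 (not isolated), via catalyst enamine 26 (not isolated), via open-chain aldehyde 27 (not isolated)
Conditions: (R)-α,α-diphenylprolinol trimethylsilyl ether (20 mol %), PhCO2H (20 mol %), CH2Cl2, rt
Reagents that add atoms: none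
Why: Benzoic acid dehydrates 24 to the o-quinone methide 25 (1-oxadiene O1=C8a–C4a=C4) while the amine converts 21 into the E-enamine 26; the enamine carbon C3 adds to the methide carbon C4 with rearomatisation of ring A, hydrolysis returns the catalyst and aldehyde 27, and the freed phenol O1 adds to the aldehyde carbon C2 to give lactol 28. The closest known reaction type is the diarylprolinol silyl ether-catalysed Michael addition/hemiacetalisation of aldehydes to o-quinone methides generated in situ, which gives trans-3,4-disubstituted chroman-2-ols. Pyran ring C is the only ring closed, by 6-exo-trig attack of O1 on the C2 carbonyl. C4 is set under catalyst control, the diphenyl(silyloxy)methyl group shielding one enamine face and the methide approaching in the synclinal open arrangement known for nitroalkenes, which translates into 4S for the (R)-catalyst. C3 is α to the aldehyde of 27 and equilibrates under the amine to the trans-diaryl (3R) arrangement, so it is relayed from C4 by thermodynamic control, and C2 is left as an anomer mixture. The step needs C–C bond formation at C4 to outrun dimerisation of 25 and trapping by arenes or oxygen, which the high nucleophilicity of the enamine, O1–H being the only free phenol and the di-ortho-substituted ring E (blocking self-cycloaddition of 25) should secure.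

Step 17
Reactants: 28 the lactol
Product: 30 (3R,4S)-7-(benzyloxy)-3-[2-(benzyloxy)-4,5-dimethoxyphenyl]-4-{4-(benzyloxy)-2-[(3R)-7-(benzyloxy)chroman-3-yl]-6-methoxyphenyl}chroman, via cyclic oxocarbenium ion 29 (not isolated)
Conditions: Et3SiH, BF3·OEt2, CH2Cl2, −78 to −30 °C
Reagents that add atoms: none
Why: Ionic hydrogenation of the lactol, in which BF3 ionises the anomeric hydroxyl to 29 and the silane delivers hydride to C2, so the O1–C2 bond and both ring stereocentres are kept.

Step 18
Reactants: 30 the tetrabenzyl ether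
Product: 31 (3R,4S)-3-(2-hydroxy-4,5-dimethoxyphenyl)-4-{4-hydroxy-2-[(3R)-7-hydroxychroman-3-yl]-6-methoxyphenyl}chroman-7-ol
Conditions: H2 (1 atm), Pd/C, EtOAc–MeOH, rt
Reagents that add atoms: none
Why: Hydrogenolysis removes the four benzyl ethers; the chroman C–O bonds are not benzylic and the diarylmethine C–C bonds are inert.

**Compound list**

1 | 2-bromo-4-hydroxybenzaldehyde | O=Cc1ccc(O)cc1Br | starting material
2 | 4-(benzyloxy)-2-bromobenzaldehyde | O=Cc1ccc(OCc2ccccc2)cc1Br | intermediate
3 | [4-(benzyloxy)-2-bromophenyl]methanol | OCc1ccc(OCc2ccccc2)cc1Br | intermediate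
4 | 4-(benzyloxy)-2-bromo-1-(bromomethyl)benzene | BrCc1ccc(OCc2ccccc2)cc1Br | intermediate
5 | methyl 2,4-dihydroxy-6-methylbenzoate | COC(=O)c1c(C)cc(O)cc1O | starting material
6 | methyl 4-(benzyloxy)-2-hydroxy-6-methylbenzoate | COC(=O)c1c(C)cc(OCc2ccccc2)cc1O | intermediate
7 | methyl 4-(benzyloxy)-2-methoxy-6-methylbenzoate | COC(=O)c1c(C)cc(OCc2ccccc2)cc1OC | intermediate
8 | methyl 4-(benzyloxy)-2-(lithiomethyl)-6-methoxybenzoate | COC(=O)c1c(C[Li])cc(OCc2ccccc2)cc1OC | intermediate
9 | 2-[5-(benzyloxy)-3-methoxy-2-(methoxycarbonyl)phenyl]acetic acid | COC(=O)c1c(CC(=O)O)cc(OCc2ccccc2)cc1OC | intermediate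
10 | (4R)-4-benzyl-1,3-oxazolidin-2-one | O=C1N[C@H](Cc2ccccc2)CO1 | starting material
11 | mixed pivalic anhydride of 9 | COC(=O)c1c(CC(=O)OC(=O)C(C)(C)C)cc(OCc2ccccc2)cc1OC | intermediate
12 | methyl 4-(benzyloxy)-2-{2-[(4R)-4-benzyl-2-oxo-1,3-oxazolidin-3-yl]-2-oxoethyl}-6-methoxybenzoate | COC(=O)c1c(CC(=O)N2[C@H](Cc3ccccc3)COC2=O)cc(OCc4ccccc4)cc1OC | intermediate
13 | sodium (Z)-enolate of 12 | COC(=O)c1c(/C=C(\O[Na])N2[C@H](Cc3ccccc3)COC2=O)cc(OCc4ccccc4)cc1OC | intermediate
14 | methyl 4-(benzyloxy)-2-{(2R)-1-[(4R)-4-benzyl-2-oxo-1,3-oxazolidin-3-yl]-3-[4-(benzyloxy)-2-bromophenyl]-1-oxopropan-2-yl}-6-methoxybenzoate | COC(=O)c1c([C@@H](Cc5ccc(OCc6ccccc6)cc5Br)C(=O)N2[C@H](Cc3ccccc3)COC2=O)cc(OCc4ccccc4)cc1OC | intermediate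
15 | (2R)-2-[5-(benzyloxy)-2-(hydroxymethyl)-3-methoxyphenyl]-3-[4-(benzyloxy)-2-bromophenyl]propan-1-ol | OCc1c([C@@H](Cc5ccc(OCc6ccccc6)cc5Br)CO)cc(OCc4ccccc4)cc1OC | intermediate
16 | {4-(benzyloxy)-2-[(3R)-7-(benzyloxy)-3,4-dihydro-2H-chromen-3-yl]-6-methoxyphenyl}methanol | OCc1c([C@@H]2COc3cc(OCc4ccccc4)ccc3C2)cc(OCc5ccccc5)cc1OC | intermediate
17 | 4-(benzyloxy)-2-[(3R)-7-(benzyloxy)-3,4-dihydro-2H-chromen-3-yl]-6-methoxybenzaldehyde | O=Cc1c([C@@H]2COc3cc(OCc4ccccc4)ccc3C2)cc(OCc5ccccc5)cc1OC | intermediate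
18 | 2-hydroxy-4,5-dimethoxybenzaldehyde | COc1cc(O)c(C=O)cc1OC | starting material
19 | 2-(benzyloxy)-4,5-dimethoxybenzaldehyde | COc1cc(OCc2ccccc2)c(C=O)cc1OC | intermediate
20 | 1-(benzyloxy)-4,5-dimethoxy-2-(2-methoxyethenyl)benzene (E/Z mixture) | COC=Cc1cc(OC)c(OC)cc1OCc1ccccc1 | intermediate
21 | 2-[2-(benzyloxy)-4,5-dimethoxyphenyl]acetaldehyde | O=CCc1cc(OC)c(OC)cc1OCc1ccccc1 | intermediate
22 | 5-(benzyloxy)-2-bromophenol | Oc1cc(OCc2ccccc2)ccc1Br | starting material
23 | lithium 5-(benzyloxy)-2-lithiophenoxide | [Li]Oc1cc(OCc2ccccc2)ccc1[Li] | intermediate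
24 | 5-(benzyloxy)-2-[{4-(benzyloxy)-2-[(3R)-7-(benzyloxy)chroman-3-yl]-6-methoxyphenyl}(hydroxy)methyl]phenol (carbinol epimers) | OC(c1ccc(OCc2ccccc2)cc1O)c1c([C@@H]2COc3cc(OCc4ccccc4)ccc3C2)cc(OCc5ccccc5)cc1OC | intermediate
25 | 3-(benzyloxy)-6-({4-(benzyloxy)-2-[(3R)-7-(benzyloxy)chroman-3-yl]-6-methoxyphenyl}methylidene)cyclohexa-2,4-dien-1-one (o-quinone methide) | O=C1C=C(OCc2ccccc2)C=CC1=Cc1c([C@@H]2COc3cc(OCc4ccccc4)ccc3C2)cc(OCc5ccccc5)cc1OC | intermediate
26 | (E)-enamine of 21 with (R)-α,α-diphenylprolinol trimethylsilyl ether | COc1cc(OCc2ccccc2)c(/C=C/N2CCC[C@@H]2C(O[Si](C)(C)C)(c2ccccc2)c2ccccc2)cc1OC | intermediate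
27 | (2R,3S)-2-[2-(benzyloxy)-4,5-dimethoxyphenyl]-3-[4-(benzyloxy)-2-hydroxyphenyl]-3-{4-(benzyloxy)-2-[(3R)-7-(benzyloxy)chroman-3-yl]-6-methoxyphenyl}propanal | COc1cc(OCc4ccccc4)c([C@H](C=O)[C@@H](c3ccc(OCc4ccccc4)cc3O)c2c(OC)cc(OCc4ccccc4)cc2[C@@H]2COc3cc(OCc4ccccc4)ccc3C2)cc1OC | intermediate
28 | (3R,4S)-7-(benzyloxy)-3-[2-(benzyloxy)-4,5-dimethoxyphenyl]-4-{4-(benzyloxy)-2-[(3R)-7-(benzyloxy)chroman-3-yl]-6-methoxyphenyl}chroman-2-ol (anomer mixture) | COc1cc(OCc4ccccc4)c([C@@H]2C(O)Oc3cc(OCc4ccccc4)ccc3[C@H]2c2c(OC)cc(OCc4ccccc4)cc2[C@@H]2COc3cc(OCc4ccccc4)ccc3C2)cc1OC | intermediate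
29 | cyclic oxocarbenium ion (O1=C2 cation) from 28 | COc1cc(OCc4ccccc4)c([C@@H]2C=[O+]c3cc(OCc4ccccc4)ccc3[C@H]2c2c(OC)cc(OCc4ccccc4)cc2[C@@H]2COc3cc(OCc4ccccc4)ccc3C2)cc1OC | intermediate
30 | (3R,4S)-7-(benzyloxy)-3-[2-(benzyloxy)-4,5-dimethoxyphenyl]-4-{4-(benzyloxy)-2-[(3R)-7-(benzyloxy)chroman-3-yl]-6-methoxyphenyl}chroman | COc1cc(OCc4ccccc4)c([C@@H]2COc3cc(OCc4ccccc4)ccc3[C@H]2c2c(OC)cc(OCc4ccccc4)cc2[C@@H]2COc3cc(OCc4ccccc4)ccc3C2)cc1OC | intermediate
31 | (3R,4S)-3-(2-hydroxy-4,5-dimethoxyphenyl)-4-{4-hydroxy-2-[(3R)-7-hydroxychroman-3-yl]-6-methoxyphenyl}chroman-7-ol | COc1cc(O)c([C@@H]2COc3cc(O)ccc3[C@H]2c2c(OC)cc(O)cc2[C@@H]2COc3cc(O)ccc3C2)cc1OC | target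

**Step count**

Total: 18 steps. Longest linear sequence: 12 steps (steps 4–11, then 15–18, from 5 to 31).

**Steps most likely to fail**

1. Step 16. The new C3–C4 bond joins two hindered benzylic carbons, so the enamine addition may be too slow and 25 may dimerise or be trapped by arenes. The facial selectivity at C4 may also be low, or mismatched with the resident (R) centre of ring F. Fallback: carbinol 24 and enol ether 20 (taken before its hydrolysis) are combined with a chiral BINOL-derived phosphoric acid (3,3'-bis(2,4,6-triisopropylphenyl) type, enantiomer chosen for 4S) in CH2Cl2. The same o-quinone methide 25 should then undergo an inverse-electron-demand oxa-Diels–Alder reaction with the much smaller enol ether, giving the 2-methoxychroman acetal F1 as a mixture at C2 and C3. Hydrolysis (aq. HCl, THF) and equilibration of C3 with catalytic pyrrolidine bring the material back to the route at lactol 28. Because ring F already carries its (R) centre, the two C4 epimers are diastereomers and can be separated by chromatography if the acid gives little bias.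

2. Step 17. The oxocarbenium ion 29 may lose the C3 proton to a 4H-chromene and so scramble C3, and the Lewis acid may ionise the electron-rich C4 position or cleave benzyl ethers. Fallback: lactol 28 is reduced through its open form 27 with NaBH4 (EtOH–THF, 0 °C) to the phenol–primary alcohol F2. A Mitsunobu cyclisation (PPh3, diisopropyl azodicarboxylate, THF, 0 °C) then re-forms the O1–C2 bond by SN2 at the primary carbon under neutral conditions and returns to the route at 30.

3. Step 15. Bromine–lithium exchange on the lithium phenoxide may be incomplete, and addition of 23 to the di-ortho-substituted aldehyde 17 may be slow, leaving protonated arene and unreacted aldehyde. Fallback: commercial 3-(benzyloxy)phenol is converted with EtMgBr (Et2O, then toluene) into bromomagnesium 3-(benzyloxy)phenoxide F3. This reagent should add to aldehyde 17 through a magnesium-chelated six-membered transition state, specifically at the position ortho to oxygen and para to the benzyloxy group (phenoxide-directed ortho-hydroxyalkylation). After aqueous work-up this gives carbinol 24 directly, where the route is rejoined.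

**Further compounds**

F1 | step 16 | (4S)-7-(benzyloxy)-3-[2-(benzyloxy)-4,5-dimethoxyphenyl]-4-{4-(benzyloxy)-2-[(3R)-7-(benzyloxy)chroman-3-yl]-6-methoxyphenyl}-2-methoxychroman (mixture at C2 and C3) | COc1cc(OCc4ccccc4)c(C2C(OC)Oc3cc(OCc4ccccc4)ccc3[C@H]2c2c(OC)cc(OCc4ccccc4)cc2[C@@H]2COc3cc(OCc4ccccc4)ccc3C2)cc1OC
F2 | step 17 | 5-(benzyloxy)-2-[(1S,2R)-2-[2-(benzyloxy)-4,5-dimethoxyphenyl]-1-{4-(benzyloxy)-2-[(3R)-7-(benzyloxy)chroman-3-yl]-6-methoxyphenyl}-3-hydroxypropyl]phenol | COc1cc(OCc4ccccc4)c([C@H](CO)[C@@H](c3ccc(OCc4ccccc4)cc3O)c2c(OC)cc(OCc4ccccc4)cc2[C@@H]2COc3cc(OCc4ccccc4)ccc3C2)cc1OC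
F3 | step 15 | bromomagnesium 3-(benzyloxy)phenoxide | Br[Mg]Oc1cccc(OCc2ccccc2)c1
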